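**Retrosynthetic overview**
1. The 14-membered carbocycle is closed last at C9–C10 by Petasis methylenation and [3,3]-sigmatropic (Claisen) rearrangement of a 13-membered allyl α-hydroxy lactone; C11 then comes from chelation-controlled reduction and the acrylic acid from the C1 isopropenyl group.
2. The oxolane (C4–O–C7) with C3 and C4 comes from a hexavalent-osmium [3+2] oxidative cyclisation of a (7R)-7,8-diol onto the E-C3=C4 alkene.
3. The E-alkene comes from Negishi coupling of a vinyl iodide (from (S)-carvone: C1, via Eschenmoser–Tanabe fragmentation and hydrozirconation) with a zinc reagent from (R)-α-hydroxy-γ-butyrolactone (C7).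
4. C12 comes from Seebach alkylation of the (R)-lactic acid dioxolanone.
5. Ring order: oxolane (step 12), 13-membered lactone (step 15), 14-membered carbocycle (step 16).

Assumption: the SMILES is read as (1S,3S,4S,7R,11R,12S) in cembrane numbering (C1 bears the C15–C17 acrylic acid, C4–O–C7 is the oxolane, C18/C19/C20 sit on C4/C8/C12); these locants are used for all intermediates.

**Route**

Step 1
Reactants: 1 (S)-(+)-carvone
Product: 2 (1S,4S,6S)-1-methyl-4-(prop-1-en-2-yl)-7-oxabicyclo[4.1.0]heptan-2-one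
Conditions: 30% H2O2, NaOH (cat.), MeOH, 0 °C
Reagents that add atoms: hydrogen peroxide, OO
Why: Weitz–Scheffer nucleophilic epoxidation touches only the enone, and attack anti to the isopropenyl group gives the single trans epoxide (both new centres are consumed in step 2).

Step 2
Reactants: 2 (1S,4S,6S)-1-methyl-4-(prop-1-en-2-yl)-7-oxabicyclo[4.1.0]heptan-2-one
Product: 4 (3R)-3-(prop-1-en-2-yl)hept-5-ynal, via epoxy ketone tosylhydrazone 3 (not isolated)
Conditions: TsNHNH2, AcOH–CH2Cl2 (1:1), −20 °C → rt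
Reagents that add atoms: none
Why: Eschenmoser–Tanabe fragmentation opens the ring to the C13 aldehyde and the C3≡C4–CH3 alkyne while the C1 stereocentre (carvone C5) is untouched.

Step 3
Reactants: 4 (3R)-3-(prop-1-en-2-yl)hept-5-ynal
Product: 7 (3R,5E)-6-iodo-3-(prop-1-en-2-yl)hept-5-en-1-ol, via bis-zirconated alkenyl alkoxide 5 (not isolated), via iodoalkenyl zirconium alkoxide 6 (not isolated)
Conditions: Cp2Zr(H)Cl (3.3 equiv), THF, 25 → 40 °C; then I2, 0 °C; aq. Na2S2O3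
Reagents that add atoms: iodine, II
Why: Cp2Zr(H)Cl reduces the aldehyde and adds syn to the alkyne (hydrozirconation) with zirconium equilibrating onto the methyl-bearing carbon, and iodinolysis with retention gives the E vinyl iodide; the 1,1-disubstituted alkene reacts far more slowly.

Step 4
Reactants: 8 (R)-α-hydroxy-γ-butyrolactone
Product: 9 (3R)-4-methylpentane-1,3,4-triol
Conditions: MeMgBr (3.5 equiv), THF, 0 °C → rt
Reagents that add atoms: methylmagnesium bromide, C[Mg]Br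
Why: Double Grignard addition to the lactone carbonyl builds the tertiary C8 carbinol; the C7 stereocentre is not touched.

Step 5
Reactants: 9 (3R)-4-methylpentane-1,3,4-triol
Product: 10 2-[(4R)-2,2,5,5-tetramethyl-1,3-dioxolan-4-yl]ethan-1-ol
Conditions: 2,2-dimethoxypropane, PPTS (cat.), acetone, rt
Reagents that add atoms: 2,2-dimethoxypropane, COC(C)(C)OC
Why: Thermodynamic ketalisation selects the five-membered dioxolane of the vicinal diol and leaves the primary alcohol free.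

Step 6
Reactants: 10 2-[(4R)-2,2,5,5-tetramethyl-1,3-dioxolan-4-yl]ethan-1-ol
Product: 11 (4R)-4-(2-iodoethyl)-2,2,5,5-tetramethyl-1,3-dioxolane
Conditions: I2, PPh3, imidazole, CH2Cl2, 0 °C
Reagents that add atoms: iodine, II
Why: Appel-type (Garegg–Samuelsson) iodination of the primary alcohol.

Step 7
Reactants: 7 (3R,5E)-6-iodo-3-(prop-1-en-2-yl)hept-5-en-1-ol; 11 (4R)-4-(2-iodoethyl)-2,2,5,5-tetramethyl-1,3-dioxolane
Product: 13 (3R,5E)-6-methyl-3-(prop-1-en-2-yl)-8-[(4R)-2,2,5,5-tetramethyl-1,3-dioxolan-4-yl]oct-5-en-1-ol, via alkylzinc iodide 12 (not isolated)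
Conditions: 11, Zn dust, LiCl, THF, 40 °C; then 7 (0.4 equiv), Pd(OAc)2 (3 mol %), SPhos (6 mol %), THF, rt
Reagents that add atoms: none
Why: Negishi sp3–sp2 coupling (oxidative addition of the vinyl iodide to zerovalent palladium) forms C4–C5 with retention of geometry, giving the E-trisubstituted alkene; the excess zinc reagent allows for the free hydroxyl.

Step 8
Reactants: 13 (3R,5E)-6-methyl-3-(prop-1-en-2-yl)-8-[(4R)-2,2,5,5-tetramethyl-1,3-dioxolan-4-yl]oct-5-en-1-ol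
Product: 14 (4R)-4-[(3E,6R)-8-iodo-3-methyl-6-(prop-1-en-2-yl)oct-3-en-1-yl]-2,2,5,5-tetramethyl-1,3-dioxolane
Conditions: I2, PPh3, imidazole, CH2Cl2, 0 °C
Reagents that add atoms: iodine, II
Why: Appel-type iodination of the primary C13 alcohol; alkenes and acetonide are inert.

Step 9
Reactants: 15 (R)-lactic acid
Product: 16 (2R,5R)-2-tert-butyl-5-methyl-1,3-dioxolan-4-one
Conditions: pivaldehyde, TsOH (cat.), pentane, reflux (Dean–Stark); recrystallisation
Reagents that add atoms: pivaldehyde, CC(C)(C)C=O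
Why: Acetalisation under thermodynamic control gives the cis acetal, whose new centre is set by the lactate centre (Seebach self-regeneration of stereocentres).

Step 10
Reactants: 14 (4R)-4-[(3E,6R)-8-iodo-3-methyl-6-(prop-1-en-2-yl)oct-3-en-1-yl]-2,2,5,5-tetramethyl-1,3-dioxolane; 16 (2R,5R)-2-tert-butyl-5-methyl-1,3-dioxolan-4-one
Product: 18 (2R,5S)-2-tert-butyl-5-methyl-5-{(3S,5E)-6-methyl-3-(prop-1-en-2-yl)-8-[(4R)-2,2,5,5-tetramethyl-1,3-dioxolan-4-yl]oct-5-en-1-yl}-1,3-dioxolan-4-one, via lithium enolate 17 (not isolated)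
Conditions: 16, LiN(i-Pr)2, THF–DMPU, −78 °C; then 14, −78 → −30 °C
Reagents that add atoms: none
Why: Seebach enolate alkylation occurs anti to the tert-butyl group, so C13 replaces the lactate hydrogen with retention and the quaternary C12 centre is (S).

Step 11
Reactants: 18 (2R,5S)-2-tert-butyl-5-methyl-5-{(3S,5E)-6-methyl-3-(prop-1-en-2-yl)-8-[(4R)-2,2,5,5-tetramethyl-1,3-dioxolan-4-yl]oct-5-en-1-yl}-1,3-dioxolan-4-one
Product: 19 (2R,5S)-2-tert-butyl-5-[(3S,5E,9R)-9,10-dihydroxy-6,10-dimethyl-3-(prop-1-en-2-yl)undec-5-en-1-yl]-5-methyl-1,3-dioxolan-4-one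
Conditions: AcOH–H2O (4:1), 40 °C
Reagents that add atoms: none
Why: Mild acid hydrolysis cleaves the labile acetonide of the secondary/tertiary diol, while the dioxolanone (an acylal) survives.

Step 12
Reactants: 19 (2R,5S)-2-tert-butyl-5-[(3S,5E,9R)-9,10-dihydroxy-6,10-dimethyl-3-(prop-1-en-2-yl)undec-5-en-1-yl]-5-methyl-1,3-dioxolan-4-one
Product: 20 (2R,5S)-2-tert-butyl-5-{(3S,5S)-5-hydroxy-5-[(2S,5R)-5-(2-hydroxypropan-2-yl)-2-methyloxolan-2-yl]-3-(prop-1-en-2-yl)pentyl}-5-methyl-1,3-dioxolan-4-one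
Conditions: K2OsO2(OH)4 (5 mol %), pyridine N-oxide (2 equiv), citric acid, Cu(OTf)2 (cat.), MeCN–pH 6.5 buffer, 60 °C
Reagents that add atoms: pyridine N-oxide, [O-][n+]1ccccc1
Why: In this oxidative cyclisation the hexavalent-osmium glycolate of the C7/C8 diol adds its O7–Os=O unit suprafacially across the E-alkene in a [3+2] cycloaddition that closes the oxolane, so chelation enforces the 2,5-cis ring (4S from 7R) and syn addition gives 3S; octavalent osmium is not generated, which should spare the isopropenyl group.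

Step 13
Reactants: 20 (2R,5S)-2-tert-butyl-5-{(3S,5S)-5-hydroxy-5-[(2S,5R)-5-(2-hydroxypropan-2-yl)-2-methyloxolan-2-yl]-3-(prop-1-en-2-yl)pentyl}-5-methyl-1,3-dioxolan-4-one
Product: 23 (2R,5S)-2-tert-butyl-5-{(3S,5S)-5-hydroxy-5-[(2S,5R)-2-methyl-5-(prop-1-en-2-yl)oxolan-2-yl]-3-(prop-1-en-2-yl)pentyl}-5-methyl-1,3-dioxolan-4-one, via C3 trimethylsilyl ether 21 (not isolated), via silylated isopropenyl oxolane 22 (not isolated)
Conditions: TMSCl (1.1 equiv), pyridine, 0 °C; then POCl3, 0 → 50 °C; aq. citric acid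
Reagents that add atoms: none
Why: The secondary C3 hydroxyl is masked in situ as its TMS ether and the tertiary C8 alcohol is dehydrated by E2 elimination of its dichlorophosphate toward a methyl group (as with linalool-oxide-type alcohols); acidic work-up frees C3–OH.

Step 14
Reactants: 23 (2R,5S)-2-tert-butyl-5-{(3S,5S)-5-hydroxy-5-[(2S,5R)-2-methyl-5-(prop-1-en-2-yl)oxolan-2-yl]-3-(prop-1-en-2-yl)pentyl}-5-methyl-1,3-dioxolan-4-one
Product: 24 (2R,5S)-2-tert-butyl-5-{(3S,5S)-3-(3-chloroprop-1-en-2-yl)-5-[(2S,5R)-5-(3-chloroprop-1-en-2-yl)-2-methyloxolan-2-yl]-5-hydroxypentyl}-5-methyl-1,3-dioxolan-4-one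
Conditions: Ca(OCl)2 (excess), CO2 (solid), CH2Cl2–H2O, 0 °C
Reagents that add atoms: calcium hypochlorite, [Ca+2].[O-]Cl.[O-]Cl
Why: Ene-type allylic chlorination by HOCl turns both isopropenyl groups into 2-(chloromethyl)vinyl groups; no stereocentre is touched.

Step 15
Reactants: 24 (2R,5S)-2-tert-butyl-5-{(3S,5S)-3-(3-chloroprop-1-en-2-yl)-5-[(2S,5R)-5-(3-chloroprop-1-en-2-yl)-2-methyloxolan-2-yl]-5-hydroxypentyl}-5-methyl-1,3-dioxolan-4-one
Product: 26 (1S,3S,4S,7R,12S) 13-membered allyl lactone (ring C11(=O)–O–C19H2–C8(=C9H2)–C7; 4,7-oxolane; 3-OH; 12-OH; C1 bearing 3-chloroprop-1-en-2-yl), via cesium carboxylate 25 (not isolated)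
Conditions: CsOH·H2O (1.05 equiv), THF–H2O, 0 °C; evaporate; DMF (2 mM), 60 °C
Reagents that add atoms: cesium hydroxide, [Cs+].[OH-]
Why: Hydroxide opens the activated dioxolanone (releasing pivaldehyde) and the cesium carboxylate displaces the oxolane-side allylic chloride under high dilution (SN2 macrolactonisation), the 13-membered ring being far easier to close than the 8-membered one from the C17 chloride.

Step 16
Reactants: 26 (1S,3S,4S,7R,12S) 13-membered allyl lactone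
Product: 30 (1S,3S,4S,7R,12S)-17-chloro-3,12-dihydroxy-4,7-epoxycembra-8(19),15-dien-11-one, via bis-silyl lactone 27 (not isolated), via bis-silyl enol ether 28 (not isolated), via bis-silyl ketone 29 (not isolated)
Conditions: BSA, TMSCl (cat.), MeCN, 50 °C, evaporate; Cp2TiMe2 (4 equiv), toluene, 80 °C, dark; then 150 °C (sealed tube); then 1 M HCl, THF, 0 °C
Reagents that add atoms: dimethyltitanocene, C[Ti](C)(C1C=CC=C1)C1C=CC=C1
Why: Petasis methylenation of the lactone carbonyl gives a cyclic allyl vinyl ether whose [3,3]-sigmatropic Claisen rearrangement (tether-enforced boat-like transition state) forms C9–C10 and the 14-membered carbocycle with the C8 exocyclic methylene; no stereocentre is created.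

Step 17
Reactants: 30 (1S,3S,4S,7R,12S)-17-chloro-3,12-dihydroxy-4,7-epoxycembra-8(19),15-dien-11-one
Product: 31 (1S,3S,4S,7R,11R,12S)-17-chloro-4,7-epoxycembra-8(19),15-diene-3,11,12-triol
Conditions: Zn(BH4)2, Et2O, −20 °C
Reagents that add atoms: none
Why: Chelation-controlled (Cram-chelate) reduction: zinc bridges the ketone and the free C12 hydroxyl and hydride enters from the methyl face, anti to the ring chain at C13, giving 11R.

Step 18
Reactants: 31 (1S,3S,4S,7R,11R,12S)-17-chloro-4,7-epoxycembra-8(19),15-diene-3,11,12-triol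
Product: 32 (1S,3S,4S,7R,11R,12S)-17-chloro-3,12-dihydroxy-4,7-epoxycembra-8(19),15-dien-11-yl acetate
Conditions: AcCl (1.1 equiv), Et3N, Bu2SnO (5 mol %), CH2Cl2, 0 °C
Reagents that add atoms: acetyl chloride, CC(Cl)=O
Why: Tin-catalysed acylation activates only the vicinal C11/C12 diol (cyclic stannylene), so the secondary C11 oxygen is acetylated in preference to the isolated hindered C3 hydroxyl and the tertiary C12 hydroxyl.

Step 19
Reactants: 32 (1S,3S,4S,7R,11R,12S)-17-chloro-3,12-dihydroxy-4,7-epoxycembra-8(19),15-dien-11-yl acetate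
Product: 34 (1S,3S,4S,7R,11R,12S)-11-acetoxy-3,12-dihydroxy-4,7-epoxycembra-8(19),15-dien-17-al, via alkoxyammonium chloride 33 (not isolated)
Conditions: N-methylmorpholine N-oxide (4 equiv), MeCN, 45 °C
Reagents that add atoms: N-methylmorpholine N-oxide, C[N+]1([O-])CCOCC1
Why: Kornblum-type (Ganem) oxidation: the N-oxide oxygen displaces the allylic chloride and loss of N-methylmorpholine gives the 2-substituted acrolein without touching the acetate or the other alkene.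

Step 20
Reactants: 34 (1S,3S,4S,7R,11R,12S)-11-acetoxy-3,12-dihydroxy-4,7-epoxycembra-8(19),15-dien-17-al
Product: 35 CNP0215199.3
Conditions: NaClO2, NaH2PO4, 2-methyl-2-butene, t-BuOH–H2O, rt
Reagents that add atoms: sodium chlorite, [Na+].[O-]Cl=O
Why: Pinnick (Lindgren–Kraus) oxidation converts the enal into the acrylic acid under buffered conditions that leave the acetate, the exocyclic alkene (HOCl scavenged) and all stereocentres intact.

**Compound list**
1 | (S)-(+)-carvone, (5S)-2-methyl-5-(prop-1-en-2-yl)cyclohex-2-en-1-one | CC1=CC[C@H](C(C)=C)CC1=O | starting material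
2 | (1S,4S,6S)-1-methyl-4-(prop-1-en-2-yl)-7-oxabicyclo[4.1.0]heptan-2-one | C[C@]12O[C@H]1C[C@H](C(C)=C)CC2=O | intermediate
3 | N-tosylhydrazone of 2 (not isolated) | C[C@]12O[C@H]1C[C@H](C(C)=C)CC2=NNS(=O)(=O)c1ccc(C)cc1 | intermediate
4 | (3R)-3-(prop-1-en-2-yl)hept-5-ynal | O=CC[C@H](C(C)=C)CC#CC | intermediate
5 | chlorobis(cyclopentadienyl)zirconium alkoxide of (3R,5E)-6-[chlorobis(cyclopentadienyl)zirconio]-3-(prop-1-en-2-yl)hept-5-en-1-ol (not isolated) | C/C(=C\C[C@@H](C(C)=C)CCO[Zr](Cl)(C1C=CC=C1)C1C=CC=C1)[Zr](Cl)(C1C=CC=C1)C1C=CC=C1 | intermediate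
6 | chlorobis(cyclopentadienyl)zirconium (3R,5E)-6-iodo-3-(prop-1-en-2-yl)hept-5-en-1-olate (not isolated) | C/C(I)=C\C[C@@H](C(C)=C)CCO[Zr](Cl)(C1C=CC=C1)C1C=CC=C1 | intermediate
7 | (3R,5E)-6-iodo-3-(prop-1-en-2-yl)hept-5-en-1-ol | OCC[C@H](C(C)=C)C/C=C(\C)I | intermediate
8 | (R)-α-hydroxy-γ-butyrolactone, (3R)-3-hydroxyoxolan-2-one | O[C@@H]1CCOC1=O | starting material
9 | (3R)-4-methylpentane-1,3,4-triol | OCC[C@@H](O)C(C)(C)O | intermediate
10 | 2-[(4R)-2,2,5,5-tetramethyl-1,3-dioxolan-4-yl]ethan-1-ol | OCC[C@H]1OC(C)(C)OC1(C)C | intermediate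
11 | (4R)-4-(2-iodoethyl)-2,2,5,5-tetramethyl-1,3-dioxolane | ICC[C@H]1OC(C)(C)OC1(C)C | intermediate
12 | {2-[(4R)-2,2,5,5-tetramethyl-1,3-dioxolan-4-yl]ethyl}zinc iodide (not isolated) | I[Zn]CC[C@H]1OC(C)(C)OC1(C)C | intermediate
13 | (3R,5E)-6-methyl-3-(prop-1-en-2-yl)-8-[(4R)-2,2,5,5-tetramethyl-1,3-dioxolan-4-yl]oct-5-en-1-ol | OCC[C@H](C(C)=C)C/C=C(\C)CC[C@H]1OC(C)(C)OC1(C)C | intermediate
14 | (4R)-4-[(3E,6R)-8-iodo-3-methyl-6-(prop-1-en-2-yl)oct-3-en-1-yl]-2,2,5,5-tetramethyl-1,3-dioxolane | ICC[C@H](C(C)=C)C/C=C(\C)CC[C@H]1OC(C)(C)OC1(C)C | intermediate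
15 | (R)-lactic acid | C[C@@H](O)C(=O)O | starting material
16 | (2R,5R)-2-tert-butyl-5-methyl-1,3-dioxolan-4-one | C[C@H]1O[C@@H](C(C)(C)C)OC1=O | intermediate
17 | lithium enolate of 16, (2R)-2-tert-butyl-5-methyl-1,3-dioxol-4-olate (not isolated) | CC1=C(O[Li])O[C@H](C(C)(C)C)O1 | intermediate
18 | (2R,5S)-2-tert-butyl-5-methyl-5-{(3S,5E)-6-methyl-3-(prop-1-en-2-yl)-8-[(4R)-2,2,5,5-tetramethyl-1,3-dioxolan-4-yl]oct-5-en-1-yl}-1,3-dioxolan-4-one | O=C1O[C@H](C(C)(C)C)O[C@@]1(C)CC[C@H](C(C)=C)C/C=C(\C)CC[C@H]1OC(C)(C)OC1(C)C | intermediate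
19 | (2R,5S)-2-tert-butyl-5-[(3S,5E,9R)-9,10-dihydroxy-6,10-dimethyl-3-(prop-1-en-2-yl)undec-5-en-1-yl]-5-methyl-1,3-dioxolan-4-one | O=C1O[C@H](C(C)(C)C)O[C@@]1(C)CC[C@H](C(C)=C)C/C=C(\C)CC[C@@H](O)C(C)(C)O | intermediate
20 | (2R,5S)-2-tert-butyl-5-{(3S,5S)-5-hydroxy-5-[(2S,5R)-5-(2-hydroxypropan-2-yl)-2-methyloxolan-2-yl]-3-(prop-1-en-2-yl)pentyl}-5-methyl-1,3-dioxolan-4-one | O=C1O[C@H](C(C)(C)C)O[C@@]1(C)CC[C@H](C(C)=C)C[C@H](O)[C@]1(C)CC[C@@H](O1)C(C)(C)O | intermediate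
21 | C3 trimethylsilyl ether of 20 (not isolated) | O=C1O[C@H](C(C)(C)C)O[C@@]1(C)CC[C@H](C(C)=C)C[C@H](O[Si](C)(C)C)[C@]1(C)CC[C@@H](O1)C(C)(C)O | intermediate
22 | C3 trimethylsilyl ether of 23 (not isolated) | O=C1O[C@H](C(C)(C)C)O[C@@]1(C)CC[C@H](C(C)=C)C[C@H](O[Si](C)(C)C)[C@]1(C)CC[C@@H](O1)C(C)=C | intermediate
23 | (2R,5S)-2-tert-butyl-5-{(3S,5S)-5-hydroxy-5-[(2S,5R)-2-methyl-5-(prop-1-en-2-yl)oxolan-2-yl]-3-(prop-1-en-2-yl)pentyl}-5-methyl-1,3-dioxolan-4-one | O=C1O[C@H](C(C)(C)C)O[C@@]1(C)CC[C@H](C(C)=C)C[C@H](O)[C@]1(C)CC[C@@H](O1)C(C)=C | intermediate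
24 | (2R,5S)-2-tert-butyl-5-{(3S,5S)-3-(3-chloroprop-1-en-2-yl)-5-[(2S,5R)-5-(3-chloroprop-1-en-2-yl)-2-methyloxolan-2-yl]-5-hydroxypentyl}-5-methyl-1,3-dioxolan-4-one | O=C1O[C@H](C(C)(C)C)O[C@@]1(C)CC[C@H](C(=C)CCl)C[C@H](O)[C@]1(C)CC[C@@H](O1)C(=C)CCl | intermediate
25 | cesium (2S,5S,7S)-5-(3-chloroprop-1-en-2-yl)-7-[(2S,5R)-5-(3-chloroprop-1-en-2-yl)-2-methyloxolan-2-yl]-2,7-dihydroxy-2-methylheptanoate (not isolated) | [Cs+].[O-]C(=O)[C@@](C)(O)CC[C@H](C(=C)CCl)C[C@H](O)[C@]1(C)CC[C@@H](O1)C(=C)CCl | intermediate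
26 | (1S,3S,4S,7R,12S) 13-membered allyl lactone: ring C11(=O)–O–C19H2–C8(=C9H2)–C7, 4,7-oxolane, 3-OH, 12-OH, 12-Me, C1 bearing 3-chloroprop-1-en-2-yl | O=C1OCC(=C)[C@H]2CC[C@](C)(O2)[C@@H](O)C[C@@H](C(=C)CCl)CC[C@]1(C)O | intermediate
27 | 3,12-bis(trimethylsilyl) ether of 26 (not isolated) | O=C1OCC(=C)[C@H]2CC[C@](C)(O2)[C@@H](O[Si](C)(C)C)C[C@@H](C(=C)CCl)CC[C@]1(C)O[Si](C)(C)C | intermediate
28 | C11-methylidene cyclic allyl vinyl ether from 27 (not isolated) | C=C1OCC(=C)[C@H]2CC[C@](C)(O2)[C@@H](O[Si](C)(C)C)C[C@@H](C(=C)CCl)CC[C@]1(C)O[Si](C)(C)C | intermediate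
29 | 3,12-bis(trimethylsilyl) ether of 30 (not isolated) | O=C1CCC(=C)[C@H]2CC[C@](C)(O2)[C@@H](O[Si](C)(C)C)C[C@@H](C(=C)CCl)CC[C@]1(C)O[Si](C)(C)C | intermediate
30 | (1S,3S,4S,7R,12S)-17-chloro-3,12-dihydroxy-4,7-epoxycembra-8(19),15-dien-11-one | O=C1CCC(=C)[C@H]2CC[C@](C)(O2)[C@@H](O)C[C@@H](C(=C)CCl)CC[C@]1(C)O | intermediate
31 | (1S,3S,4S,7R,11R,12S)-17-chloro-4,7-epoxycembra-8(19),15-diene-3,11,12-triol | O[C@@H]1CCC(=C)[C@H]2CC[C@](C)(O2)[C@@H](O)C[C@@H](C(=C)CCl)CC[C@]1(C)O | intermediate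
32 | (1S,3S,4S,7R,11R,12S)-17-chloro-3,12-dihydroxy-4,7-epoxycembra-8(19),15-dien-11-yl acetate | CC(=O)O[C@@H]1CCC(=C)[C@H]2CC[C@](C)(O2)[C@@H](O)C[C@@H](C(=C)CCl)CC[C@]1(C)O | intermediate
33 | 4-methyl-4-(C17-oxy)morpholin-4-ium chloride derived from 32 (not isolated) | CC(=O)O[C@@H]1CCC(=C)[C@H]2CC[C@](C)(O2)[C@@H](O)C[C@@H](C(=C)CO[N+]3(C)CCOCC3)CC[C@]1(C)O.[Cl-] | intermediate
34 | (1S,3S,4S,7R,11R,12S)-11-acetoxy-3,12-dihydroxy-4,7-epoxycembra-8(19),15-dien-17-al | CC(=O)O[C@@H]1CCC(=C)[C@H]2CC[C@](C)(O2)[C@@H](O)C[C@@H](C(=C)C=O)CC[C@]1(C)O | intermediate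
35 | CNP0215199.3, (1S,3S,4S,7R,11R,12S)-11-acetoxy-3,12-dihydroxy-4,7-epoxycembra-8(19),15-dien-17-oic acid | C=C(C(=O)O)[C@H]1CC[C@](C)(O)[C@H](OC(C)=O)CCC(=C)[C@H]2CC[C@](C)(O2)[C@@H](O)C1 | target

**Totals**
Total steps: 20. Longest linear sequence: 16 steps (from 1 through steps 1–3, 7, 8, 10–20).

**Steps most likely to fail**

Step 16 is the most uncertain: a hindered α-siloxy lactone must be methylenated and the [3,3] shift has to pass through a boat-like transition state. The fallback sets out from 24. The lithium enolate of methyl acetate (LiN(i-Pr)2, MeOAc, THF, −78 °C) opens the dioxolanone in a Claisen condensation to give methyl (4S,7S,9S)-7-(3-chloroprop-1-en-2-yl)-9-[(2S,5R)-5-(3-chloroprop-1-en-2-yl)-2-methyloxolan-2-yl]-4,9-dihydroxy-4-methyl-3-oxononanoate F1. Cs2CO3 in dilute DMF then closes the 14-membered carbocycle by C-alkylation with the oxolane-side allylic chloride to give the C10-methoxycarbonyl derivative of 30 F2. Krapcho dealkoxycarbonylation (LiCl, wet DMSO, 130 °C) comes back to the route at 30; steps 15 and 16 are both bypassed.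

Step 10 alkylates a quaternary-centre-forming enolate with an unactivated primary iodide. The fallback sets out from 13. Dess–Martin oxidation gives (3R,5E)-6-methyl-3-(prop-1-en-2-yl)-8-[(4R)-2,2,5,5-tetramethyl-1,3-dioxolan-4-yl]oct-5-enal F3. Aldol addition of enolate 17, again anti to the tert-butyl group, gives the C13-hydroxy derivative of 18 F4 as a C13 epimer mixture. PhOC(S)Cl and pyridine convert it into the C13 O-phenyl thionocarbonate of F4 F5, and Barton–McCombie reduction (Bu3SnH, AIBN, toluene, 80 °C) removes the C13 oxygen and comes back to the route at 18.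

Step 18 has to tell apart two hindered secondary hydroxyls (C11 and C3). The fallback sets out from 31. MeC(OMe)3 and PPTS tie up only the vicinal C11/C12 diol as the C11,C12 cyclic methyl orthoacetate of 31 F6, which the isolated C3 hydroxyl cannot form. Aqueous AcOH opens it to the monoacetate, which settles on the secondary oxygen, and the route is rejoined at 32.

Further compounds
F1 | step 16 | methyl (4S,7S,9S)-7-(3-chloroprop-1-en-2-yl)-9-[(2S,5R)-5-(3-chloroprop-1-en-2-yl)-2-methyloxolan-2-yl]-4,9-dihydroxy-4-methyl-3-oxononanoate | COC(=O)CC(=O)[C@@](C)(O)CC[C@H](C(=C)CCl)C[C@H](O)[C@]1(C)CC[C@@H](O1)C(=C)CCl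
F2 | step 16 | C10-methoxycarbonyl derivative of 30 (C10 epimers) | COC(=O)C1CC(=C)[C@H]2CC[C@](C)(O2)[C@@H](O)C[C@@H](C(=C)CCl)CC[C@](C)(O)C1=O
F3 | step 10 | (3R,5E)-6-methyl-3-(prop-1-en-2-yl)-8-[(4R)-2,2,5,5-tetramethyl-1,3-dioxolan-4-yl]oct-5-enal | O=CC[C@H](C(C)=C)C/C=C(\C)CC[C@H]1OC(C)(C)OC1(C)C
F4 | step 10 | C13-hydroxy derivative of 18 (C13 epimers) | O=C1O[C@H](C(C)(C)C)O[C@@]1(C)C(O)C[C@H](C(C)=C)C/C=C(\C)CC[C@H]1OC(C)(C)OC1(C)C
F5 | step 10 | C13 O-phenyl thionocarbonate of F4 | O=C1O[C@H](C(C)(C)C)O[C@@]1(C)C(OC(=S)Oc1ccccc1)C[C@H](C(C)=C)C/C=C(\C)CC[C@H]1OC(C)(C)OC1(C)C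
F6 | step 18 | C11,C12 cyclic methyl orthoacetate of 31 | COC1(C)O[C@@H]2CCC(=C)[C@H]3CC[C@](C)(O3)[C@@H](O)C[C@@H](C(=C)CCl)CC[C@]2(C)O1
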